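**Plan**
- Retrosynthesis: ring C is opened last at C19–C20 (C19 carbanion onto a C20 acyl carbon). Before that, C2=C3 and the acyl C–O bond of a C8–O–C20 lactone are cut, then C7–C8 between a ring-D alkenyl iodide and a ring-A/B aldehyde.
- Forward: rings A/B by Robinson annulation, with ring B then carrying C19 on C18 and the quaternary C9 (Me, CHO). Ring D comes from a silyloxycyclopentenone. The fragments are joined at C7–C8, the lactone is closed onto C3, and ring C is formed last.
- Stereochemistry: C12 from a chiral-imine Michael addition; C17/C18 from dissolving-metal reduction and aldol; C9 from α-face cyclopropanation and hydrogenolysis; C5 from the chiral pool; C8 from a ligand-controlled Ni/Cr coupling; C6/C7 from hydroxyl-directed hydrogenation.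
- Enabling feature: the C8 oxygen lies 1,5 to C20 across ring C (cyclooctene). A six-membered lactone O–C20(=O)–C2=C3–C7–C8, fused to ring D (cyclopentane) at C3–C7, therefore locks C20 cis to C7 on the tetrasubstituted C2=C3 olefin before ring C exists. It also holds C20 within reach of C19 on ring B.

Key step: step 23

Remark: backbone carbons are numbered C1–C20 along the target SMILES with branch atoms skipped (C2=C3 olefin; ring D = C3–C7; ring C = C2, C3, C7, C8, C9, C18, C19, C20; ring B = C9–C12, C17, C18; ring A = C12–C17); on rings A/B, β is the face of the C12 methyl.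
Assumption: the (R)-phenylethylamine imine is taken to give the (S)-quaternary centre in step 3, the mirror image of the (S)-amine to (R)-10-methyloctalone case.
Assumption: the (R)-oxazoline sulfonamide ligand is taken to give the required C8 epimer in step 16; if its sense is opposite, the (S)-ligand is used with no other change.

**Route**

Step 1
Reactants: 1 3,3-dimethylcyclohexan-1-one
Product: 2 2,5,5-trimethylcyclohexan-1-one (racemic)
Conditions: LiN(i-Pr)2, THF, −78 °C; MeI, −78 → 0 °C
Reagents that add atoms: iodomethane (CI)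
Why: Kinetic enolate alkylation: LiN(i-Pr)2 deprotonates C6, the α-carbon not flanked by the quaternary centre, and MeI gives the 2-methyl ketone, whose racemic centre is re-formed in step 3.

Step 2
Reactants: 2 2,5,5-trimethylcyclohexan-1-one; 3 (R)-1-phenylethylamine
Product: 4 N-[(R)-1-phenylethyl] imine of 2
Conditions: TsOH (cat.), toluene, reflux, water separator
Reagents that add atoms: none
Why: Acid-catalysed imine condensation driven by azeotropic removal of water; the ring α-centre stays labile through the enamine tautomer.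

Step 3
Reactants: 4 imine; 5 but-3-en-2-one
Product: 7 (S)-2,5,5-trimethyl-2-(3-oxobutyl)cyclohexan-1-one, via imine adduct 6 (not isolated)
Conditions: THF, 25 °C, 3 d; then 20% aq. AcOH, 25 °C
Reagents that add atoms: water (O)
Why: Deracemising Michael addition of the chiral imine: its more substituted secondary enamine tautomer adds to the enone through a compact aza-ene-like transition state, the phenyl group covering one face so that quaternary C12 is set as S, and hydrolysis returns the auxiliary.

Step 4
Reactants: 7 (S)-diketone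
Product: 8 (S)-4a,7,7-trimethyl-4,4a,5,6,7,8-hexahydronaphthalen-2(3H)-one
Conditions: NaOMe, MeOH, 60 °C
Reagents that add atoms: none
Why: Intramolecular aldol condensation (the ring-closing half of a Robinson annulation) of the methyl ketone onto the ring carbonyl gives ring B as the C9 enone without touching C12.

Step 5
Reactants: 8 octalone
Product: 10 trans-decalone with equatorial C18 hydroxymethyl, via lithium enolate 9 (not isolated)
Conditions: Li, NH3/THF, t-BuOH (1 equiv), −78 °C; isoprene; NH3 removed; CH2O (gas), THF, −78 °C; aq. NH4Cl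
Reagents that add atoms: formaldehyde (C=O)
Why: Dissolving-metal reduction of the enone protonates C17 axially to give the trans ring fusion (17-H anti to the C12 methyl) and a regiodefined C9/C18 lithium enolate; its aldol reaction with formaldehyde places C19 on C18 in the equatorial (α) position, which avoids the 1,3-diaxial contact with the angular methyl and is also the thermodynamic arrangement at this enolisable centre.

Step 6
Reactants: 10 hydroxymethyl decalone
Product: 11 C19 triisopropylsilyl ether of 10
Conditions: i-Pr3SiCl, imidazole, DMF, 25 °C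
Reagents that add atoms: chlorotriisopropylsilane (CC(C)[Si](Cl)(C(C)C)C(C)C)
Why: Standard silylation of the primary alcohol; the triisopropylsilyl ether is chosen because it survives the acidic hydrogenolysis of step 10.

Step 7
Reactants: 11 silyl ether ketone
Product: 12 C9 enol triflate (C9=C10)
Conditions: KN(SiMe3)2, THF, −78 °C; PhNTf2, −78 → 0 °C
Reagents that add atoms: N-phenylbis(trifluoromethanesulfonimide) (O=S(=O)(N(c1ccccc1)S(=O)(=O)C(F)(F)F)C(F)(F)F)
Why: Kinetic deprotonation occurs at the C10 methylene (the C18 methine is hindered) and O-sulfonylation of the potassium enolate gives the C9=C10 enol triflate regioselectively.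

Step 8
Reactants: 12 enol triflate
Product: 13 allylic alcohol (C8 hydroxymethyl on C9=C10)
Conditions: Bu3SnCH2OH, Pd(PPh3)4 (cat.), LiCl, dioxane, 100 °C
Reagents that add atoms: (tributylstannyl)methanol (CCCC[Sn](CCCC)(CCCC)CO)
Why: Stille coupling: oxidative addition of the enol triflate to zerovalent palladium, chloride-assisted transmetalation of the hydroxymethyl group from tin and reductive elimination give the primary allylic alcohol in one step.

Step 9
Reactants: 13 allylic alcohol
Product: 14 9α,10α-methylene (cyclopropane) alcohol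
Conditions: Et2Zn, CH2I2, CH2Cl2, 0 °C
Reagents that add atoms: diiodomethane (ICI)
Why: Hydroxyl-assisted Simmons–Smith cyclopropanation: the zinc carbenoid held by the C8 alkoxide adds to the α face because the axial C12 methyl screens the β face at C10 (the usual outcome for a trans-decalin 2-ene with a 1,3-related angular methyl), which fixes the future C9 methyl as α and C8 as β.

Step 10
Reactants: 14 cyclopropane
Product: 15 (9S,12S,17S,18S) alcohol with 9α-methyl and 9β-hydroxymethyl
Conditions: H2 (3 bar), PtO2, AcOH, 25 °C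
Reagents that add atoms: none
Why: Catalytic hydrogenolysis of the cyclopropane over platinum cleaves the least substituted ring bond (C10–CH2), so the bridging methylene becomes the axial C9 methyl with C9 unchanged in configuration.

Step 11
Reactants: 15 alcohol
Product: 16 (9S,12S,17S,18S) C8 aldehyde
Conditions: DMP (triacetoxy benziodoxolone periodinane), NaHCO3, CH2Cl2, 25 °C
Reagents that add atoms: none
Why: Hypervalent-iodine oxidation of the neopentyl primary alcohol stops cleanly at the non-enolisable aldehyde.

Step 12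
Reactants: 17 (R)-4-(tert-butyldimethylsilyloxy)cyclopent-2-en-1-one
Product: 19 trimethylsilyl enol ether of (3R,4R)-4-(tert-butyldimethylsilyloxy)-3-methylcyclopentanone, via lithium enolate 18 (not isolated)
Conditions: Me2CuLi (from MeLi and CuI), Et2O/THF, −78 °C; then Me3SiCl, Et3N, −78 → 0 °C
Reagents that add atoms: lithium dimethylcuprate ([Li+].C[Cu-]C); chlorotrimethylsilane (C[Si](C)(C)Cl)
Why: Conjugate addition of the cuprate anti to the silyloxy group followed by O-silylation of the regiodefined enolate; the new methyl-bearing centre is transient.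

Step 13
Reactants: 19 silyl enol ether
Product: 20 (R)-4-(tert-butyldimethylsilyloxy)-3-methylcyclopent-2-en-1-one
Conditions: Pd(OAc)2 (1 equiv), MeCN, 25 °C
Reagents that add atoms: none
Why: Saegusa–Ito oxidation: the palladium enolate can only undergo β-hydride elimination towards the methyl-bearing carbon, which regenerates the enone as its 3-methyl homologue with C5 untouched.

Step 14
Reactants: 20 3-methyl enone
Product: 21 (R)-4-(tert-butyldimethylsilyloxy)-2-iodo-3-methylcyclopent-2-en-1-one
Conditions: I2, pyridine/CH2Cl2, DMAP (cat.), 25 °C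
Reagents that add atoms: iodine (II)
Why: α-Iodination of the enone by the pyridine-mediated addition–iodination–elimination sequence; β-substituted cyclopentenones react more slowly but in the same way.

Step 15
Reactants: 21 silyl iodoenone
Product: 22 (R)-4-hydroxy-2-iodo-3-methylcyclopent-2-en-1-one
Conditions: HF (48% aq.), MeCN, 0 °C
Reagents that add atoms: none
Why: Acidic fluoride desilylation frees the C5 hydroxyl, wanted as a directing group in step 17, without the base that would damage a 4-hydroxycyclopentenone.

Step 16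
Reactants: 16 C8 aldehyde; 22 hydroxy iodoenone
Product: 24 (5R,8S,9S,12S,17S,18S) C7–C8 coupled enone diol, via alkenylchromium 23 (not isolated)
Conditions: CrCl2 (4 equiv), (R)-N-[2-(4-isopropyl-4,5-dihydrooxazol-2-yl)-6-methylphenyl]methanesulfonamide, Et3N, NiCl2 (cat.), THF, 25 °C
Reagents that add atoms: none
Why: Nozaki–Hiyama–Kishi coupling: nickel-catalysed formation of the alkenylchromium species and its 1,2-addition to the non-enolisable aldehyde form C7–C8 while tolerating the free hydroxyl and the enone; because the quaternary C9 offers only a weak Felkin–Anh bias, the C8 configuration is imposed by the chiral sulfonamide ligand on chromium.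

Step 17
Reactants: 24 enone diol
Product: 25 (5R,6R,7R,8R,9S,12S,17S,18S) cyclopentanone diol
Conditions: H2 (30 bar), [Ir(cod)(PCy3)(py)]PF6 (10 mol %), CH2Cl2, 25 °C
Reagents that add atoms: none
Why: Hydroxyl-directed homogeneous hydrogenation: A(1,3) strain with the C6 methyl turns the C8 substituents so that the decalin covers one face of the tetrasubstituted C6=C7 bond while 8-OH and 5-OH lie on the other, so iridium bound to these hydroxyls delivers both hydrogens cis from that face and sets C6 and C7 (6-H, 7-H and 5-O cis; methyl and C8 cis).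

Step 18
Reactants: 25 cyclopentanone diol
Product: 26 5-O-tert-butyldiphenylsilyl ether of 25
Conditions: t-BuPh2SiCl, imidazole, DMF, 25 °C
Reagents that add atoms: tert-butylchlorodiphenylsilane (CC(C)(C)[Si](Cl)(c1ccccc1)c1ccccc1)
Why: Silylation distinguishes the accessible ring-D secondary hydroxyl from the neopentyl-type 8-OH, which stays free.

Step 19
Reactants: 26 silyl ether alcohol; 27 2-(diethoxyphosphoryl)propanoic acid
Product: 28 C8 2-(diethoxyphosphoryl)propanoate of 26
Conditions: DCC, DMAP, CH2Cl2, 0 → 25 °C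
Reagents that add atoms: none
Why: Steglich esterification (carbodiimide activation, acyl transfer by DMAP) acylates the hindered 8-OH under conditions mild enough for the β-hydroxy ketone.

Step 20
Reactants: 28 phosphonate ester
Product: 29 C8–O–C20 unsaturated δ-lactone (19-O-triisopropylsilyl)
Conditions: LiCl, i-Pr2NEt, MeCN, 25 → 45 °C
Reagents that add atoms: none
Why: Intramolecular Horner–Wadsworth–Emmons olefination under mild LiCl/amine conditions: the phosphonate carbanion adds to the C3 ketone and elimination closes the six-membered lactone, in which C2=C3 is necessarily formed with C20 cis to C7.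

Step 21
Reactants: 29 silyl lactone
Product: 30 lactone C19 alcohol
Conditions: HF·pyridine, pyridine, THF, 0 → 25 °C
Reagents that add atoms: none
Why: Acidic fluoride cleaves the primary triisopropylsilyl ether much faster than the hindered secondary tert-butyldiphenylsilyl ether and leaves the lactone intact.

Step 22
Reactants: 30 lactone alcohol
Product: 31 C19 iodide with C8–O–C20 unsaturated lactone
Conditions: I2, PPh3, imidazole, CH2Cl2, 0 → 25 °C
Reagents that add atoms: iodine (II)
Why: Appel-type iodination through the alkoxyphosphonium salt converts the primary alcohol into the iodide by SN2 displacement under neutral conditions.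

Step 23
Reactants: 31 iodo lactone
Product: 34 tetracyclic C20 enone with free 8-OH (5-O-tert-butyldiphenylsilyl), via alkylsamarium 32 (not isolated), via samarium hemiketalate 33 (not isolated)
Conditions: SmI2 (2.5 equiv), HMPA, THF, −78 → −20 °C; then aq. NH4Cl
Reagents that add atoms: none
Why: Two single-electron transfers from divalent samarium convert the C19–I bond, through the primary radical, into alkylsamarium 32, which adds to the lactone carbonyl C20 to give the bridged 9-oxabicyclo[3.3.1]nonene hemiketalate 33; on quench this opens by C20–O cleavage to the C20 enone with free 8-OH, so the C8–O–C20 tether is exchanged for the C19–C20 bond. The closest known reaction type is the SmI2-promoted intramolecular nucleophilic acyl substitution of iodoalkyl lactones to hydroxy cycloalkanones, an intramolecular Barbier-type acylation. Ring C closes by 1,2-addition of C19 to C20 through a six-membered array (C19–C18–C9–C8–O–C20, trans-fused to ring B because C8 and C19 are trans-diequatorial), which amounts to a two-atom expansion of the six-membered lactone to the eight-membered carbocycle. No stereocentre is created: C20 is tetrahedral only in 33, and the C2=C3 geometry was fixed by the lactone and cannot change. The step needs iodide reduction and 1,2-attack to win over conjugate reduction of the enoate, over 6-exo radical addition to C3 and over reduction of the enone product; the fully substituted C3, HMPA (fast radical-to-organosamarium conversion), low temperature, the absence of a proton source and the masking of the ketone as 33 until quench secure this.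

Step 24
Reactants: 34 hydroxy enone
Product: 35 C20 allylic alcohol (C20 epimers)
Conditions: NaBH4, CeCl3·7H2O, MeOH, −40 °C
Reagents that add atoms: none
Why: Luche reduction: cerium-assisted 1,2-hydride addition to the enone (which equilibrates out of its transannular hemiketal form) gives the allylic alcohol; the new C20 centre is removed in step 25, so either epimer serves.

Step 25
Reactants: 35 allylic alcohol
Product: 36 5-O-tert-butyldiphenylsilyl ether of the target
Conditions: Et3SiH (excess), CF3CO2H, CH2Cl2, −40 → −20 °C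
Reagents that add atoms: none
Why: Ionic deoxygenation: the allylic alcohol ionises to the C20–C2–C3 allyl cation (tertiary at C3) and Et3SiH delivers hydride to the less hindered secondary terminus C20, so the tetrasubstituted C2=C3 bond stays in place, the eight-membered ring holds its cis geometry, and at this temperature protonation of the olefin does not compete.

Step 26
Reactants: 36 silyl ether
Product: 37 CNP0213887.1 (5R,6R,7S,8R,9S,12S,17S,18S)
Conditions: Bu4NF, THF, 25 → 50 °C
Reagents that add atoms: none
Why: Fluoride desilylation of the secondary silyl ether gives the diol without affecting the olefin.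

**Compound list**
1 | 3,3-dimethylcyclohexan-1-one | O=C1CCCC(C)(C)C1 | starting material
2 | 2,5,5-trimethylcyclohexan-1-one (racemic) | CC1CCC(C)(C)CC1=O | intermediate
3 | (R)-1-phenylethylamine | C[C@@H](N)c1ccccc1 | starting material
4 | N-[(R)-1-phenylethyl] imine of 2 (ring α-centre unfixed) | CC1CCC(C)(C)CC1=N[C@H](C)c1ccccc1 | intermediate
5 | but-3-en-2-one (methyl vinyl ketone) | CC(=O)C=C | starting material
6 | N-[(R)-1-phenylethyl] imine of (S)-diketone 7 at the ring carbonyl | CC(=O)CC[C@]1(C)CCC(C)(C)CC1=N[C@H](C)c1ccccc1 | intermediate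
7 | (S)-2,5,5-trimethyl-2-(3-oxobutyl)cyclohexan-1-one | CC(=O)CC[C@]1(C)CCC(C)(C)CC1=O | intermediate
8 | (S)-4a,7,7-trimethyl-4,4a,5,6,7,8-hexahydronaphthalen-2(3H)-one (C9 ketone, C18=C17) | O=C1CC[C@]2(C)CCC(C)(C)CC2=C1 | intermediate
9 | lithium C9-enolate (C9=C18) of the trans-fused decalone, 17α-H | [Li]OC=1CC[C@]2(C)CCC(C)(C)C[C@H]2C=1 | intermediate
10 | (1R,4aS,8aS)-1-(hydroxymethyl)-4a,7,7-trimethyloctahydronaphthalen-2(1H)-one (trans-fused; C19 equatorial, α) | O=C1CC[C@]2(C)CCC(C)(C)C[C@H]2[C@@H]1CO | intermediate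
11 | C19 triisopropylsilyl ether of 10 | O=C1CC[C@]2(C)CCC(C)(C)C[C@H]2[C@@H]1CO[Si](C(C)C)(C(C)C)C(C)C | intermediate
12 | C9 enol triflate of 11 (C9=C10) | O=S(=O)(OC1=CC[C@]2(C)CCC(C)(C)C[C@H]2[C@@H]1CO[Si](C(C)C)(C(C)C)C(C)C)C(F)(F)F | intermediate
13 | C9=C10 olefin bearing C8 hydroxymethyl on C9 and C19 silyloxymethyl on C18 | OCC1=CC[C@]2(C)CCC(C)(C)C[C@H]2[C@@H]1CO[Si](C(C)C)(C(C)C)C(C)C | intermediate
14 | 9α,10α-methylene cyclopropane with 9β-hydroxymethyl | OC[C@@]1(C3)[C@H]3C[C@]2(C)CCC(C)(C)C[C@H]2[C@@H]1CO[Si](C(C)C)(C(C)C)C(C)C | intermediate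
15 | (9S,12S,17S,18S) decalin: 9α-methyl, 9β-hydroxymethyl (C8), 18α-(silyloxymethyl), trans-fused | OC[C@@]1(C)CC[C@]2(C)CCC(C)(C)C[C@H]2[C@@H]1CO[Si](C(C)C)(C(C)C)C(C)C | intermediate
16 | (9S,12S,17S,18S) C8 aldehyde of 15 | O=C[C@@]1(C)CC[C@]2(C)CCC(C)(C)C[C@H]2[C@@H]1CO[Si](C(C)C)(C(C)C)C(C)C | intermediate
17 | (R)-4-(tert-butyldimethylsilyloxy)cyclopent-2-en-1-one | O=C1C[C@@H](O[Si](C)(C)C(C)(C)C)C=C1 | starting material
18 | lithium enolate of (3R,4R)-4-(tert-butyldimethylsilyloxy)-3-methylcyclopentanone (methyl trans to silyloxy) | [Li]OC=1C[C@@H](O[Si](C)(C)C(C)(C)C)[C@H](C)C=1 | intermediate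
19 | trimethylsilyl enol ether corresponding to 18 | C[Si](C)(C)OC=1C[C@@H](O[Si](C)(C)C(C)(C)C)[C@H](C)C=1 | intermediate
20 | (R)-4-(tert-butyldimethylsilyloxy)-3-methylcyclopent-2-en-1-one | O=C1C[C@@H](O[Si](C)(C)C(C)(C)C)C(C)=C1 | intermediate
21 | (R)-4-(tert-butyldimethylsilyloxy)-2-iodo-3-methylcyclopent-2-en-1-one | O=C1C[C@@H](O[Si](C)(C)C(C)(C)C)C(C)=C1I | intermediate
22 | (R)-4-hydroxy-2-iodo-3-methylcyclopent-2-en-1-one | O=C1C[C@@H](O)C(C)=C1I | intermediate
23 | C7 alkenylchromium dichloride derived from 22 | O=C1C[C@@H](O)C(C)=C1[Cr](Cl)Cl | intermediate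
24 | (5R,8S,9S,12S,17S,18S) enone diol: ring-D C3 enone (C6=C7) carrying the C8 carbinol and decalin; 8S only because C7 is olefinic, same spatial arrangement as 8R in 25–37 | O=C1C[C@@H](O)C(C)=C1[C@@H](O)[C@@]1(C)CC[C@]2(C)CCC(C)(C)C[C@H]2[C@@H]1CO[Si](C(C)C)(C(C)C)C(C)C | intermediate
25 | (5R,6R,7R,8R,9S,12S,17S,18S) cyclopentanone diol (5-OH, 6-H, 7-H cis) | O=C1C[C@@H](O)[C@H](C)[C@@H]1[C@@H](O)[C@@]1(C)CC[C@]2(C)CCC(C)(C)C[C@H]2[C@@H]1CO[Si](C(C)C)(C(C)C)C(C)C | intermediate
26 | 5-O-tert-butyldiphenylsilyl ether of 25 | O=C1C[C@@H](O[Si](c2ccccc2)(c2ccccc2)C(C)(C)C)[C@H](C)[C@@H]1[C@@H](O)[C@@]1(C)CC[C@]2(C)CCC(C)(C)C[C@H]2[C@@H]1CO[Si](C(C)C)(C(C)C)C(C)C | intermediate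
27 | 2-(diethoxyphosphoryl)propanoic acid (racemic) | CCOP(=O)(OCC)C(C)C(=O)O | starting material
28 | C8 2-(diethoxyphosphoryl)propanoate of 26 (epimers at the phosphonate carbon) | O=C1C[C@@H](O[Si](c2ccccc2)(c2ccccc2)C(C)(C)C)[C@H](C)[C@@H]1[C@@H](OC(=O)C(C)P(=O)(OCC)OCC)[C@@]1(C)CC[C@]2(C)CCC(C)(C)C[C@H]2[C@@H]1CO[Si](C(C)C)(C(C)C)C(C)C | intermediate
29 | (5R,6R,7S,8R) C8–O–C20 unsaturated δ-lactone fused to ring D, 19-O-triisopropylsilyl | CC1=C2C[C@@H](O[Si](c3ccccc3)(c3ccccc3)C(C)(C)C)[C@H](C)[C@@H]2[C@@H](OC1=O)[C@@]1(C)CC[C@]2(C)CCC(C)(C)C[C@H]2[C@@H]1CO[Si](C(C)C)(C(C)C)C(C)C | intermediate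
30 | lactone with free C19 alcohol | CC1=C2C[C@@H](O[Si](c3ccccc3)(c3ccccc3)C(C)(C)C)[C@H](C)[C@@H]2[C@@H](OC1=O)[C@@]1(C)CC[C@]2(C)CCC(C)(C)C[C@H]2[C@@H]1CO | intermediate
31 | C19 iodide with C8–O–C20 unsaturated lactone (5-O-tert-butyldiphenylsilyl) | CC1=C2C[C@@H](O[Si](c3ccccc3)(c3ccccc3)C(C)(C)C)[C@H](C)[C@@H]2[C@@H](OC1=O)[C@@]1(C)CC[C@]2(C)CCC(C)(C)C[C@H]2[C@@H]1CI | intermediate
32 | C19 alkylsamarium diiodide of the lactone | CC1=C2C[C@@H](O[Si](c3ccccc3)(c3ccccc3)C(C)(C)C)[C@H](C)[C@@H]2[C@@H](OC1=O)[C@@]1(C)CC[C@]2(C)CCC(C)(C)C[C@H]2[C@@H]1C[Sm](I)I | intermediate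
33 | samarium salt of the bridged C20 hemiketal (C19–C20 formed, C8–O–C20 still intact) | CC1=C2C[C@@H](O[Si](c3ccccc3)(c3ccccc3)C(C)(C)C)[C@H](C)[C@@H]2[C@@H](O[C@@]14[O-])[C@@]1(C)CC[C@]2(C)CCC(C)(C)C[C@H]2[C@@H]1C4.[Sm+3].[I-].[I-] | intermediate
34 | tetracyclic C20 enone with free 8-OH, 5-O-tert-butyldiphenylsilyl | C/C1=C2\C[C@@H](O[Si](c3ccccc3)(c3ccccc3)C(C)(C)C)[C@H](C)[C@@H]2[C@@H](O)[C@@]2(C)CC[C@]3(C)CCC(C)(C)C[C@H]3[C@@H]2CC1=O | intermediate
35 | C20 allylic alcohol (C20 epimers), 8-OH free | C/C1=C2\C[C@@H](O[Si](c3ccccc3)(c3ccccc3)C(C)(C)C)[C@H](C)[C@@H]2[C@@H](O)[C@@]2(C)CC[C@]3(C)CCC(C)(C)C[C@H]3[C@@H]2CC1O | intermediate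
36 | 5-O-tert-butyldiphenylsilyl ether of the target | C/C1=C2\C[C@@H](O[Si](c3ccccc3)(c3ccccc3)C(C)(C)C)[C@H](C)[C@@H]2[C@@H](O)[C@@]2(C)CC[C@]3(C)CCC(C)(C)C[C@H]3[C@@H]2CC1 | intermediate
37 | CNP0213887.1, (5R,6R,7S,8R,9S,12S,17S,18S)-5,8-diol | C/C1=C2\C[C@@H](O)[C@H](C)[C@@H]2[C@@H](O)[C@@]2(C)CC[C@]3(C)CCC(C)(C)C[C@H]3[C@@H]2CC1 | target

**Step count**
Total: 26 steps. Longest linear sequence: 22 steps (steps 1–11, then 16–26); the ring-D branch is steps 12–15.

**Steps most likely to fail**

Step 16. Addition of a tetrasubstituted alkenylchromium to the neopentyl aldehyde may be slow, and facial control at C8 by the ligand may be poor. Fallback (from 21 and 16, rejoining at 24): the union is made with an organolithium and C8 is set afterwards by reduction. Iodoenone 21 is converted into its ethylene ketal F1 (ethylene glycol, TsOH, benzene, reflux). Iodine–lithium exchange (t-BuLi, Et2O, −78 °C) gives the alkenyllithium F2, which adds to aldehyde 16 to give the C8 carbinol mixture F3. Oxidation with DMP gives the ketone F4. Oxazaborolidine-catalysed borane reduction (Corey–Bakshi–Shibata), with the catalyst antipode chosen to reinforce hydride delivery anti to the axial C9 methyl, gives the single carbinol F5. Dilute aqueous HF in MeCN at 0 °C then removes the ketal and the ring-D silyl ether to give 24.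

Step 17. The tetrasubstituted, conjugated C6=C7 bond may resist hydrogenation, or the allylic alcohol may isomerise on iridium. Fallback (from 17 and 16, rejoining at 25): the C6 methyl is introduced after the fragment union instead of before it. Enone 17 is iodinated directly (I2, pyridine) to the 2-iodoenone F6. Its Ni/Cr coupling with 16 under the conditions of step 16 proceeds through the alkenylchromium F7 to the des-methyl adduct F8. Excess Me2CuLi adds the methyl to C6 anti to the silyloxy group to give the enolate F9. Kinetic protonation at −78 °C from the face opposite the new methyl gives the ketone F10 with the methyl and C8 cis. Aqueous HF in MeCN removes the silyl ether to give 25.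

Step 23. The primary radical or the samarium reagent may be diverted to conjugate reduction or protonation, and the medium-ring closure may stall. Fallback (from 31, rejoining at 35): the acyl carbon is taken to the aldehyde oxidation level while the template is kept. Lactone 31 is reduced with i-Bu2AlH (CH2Cl2, −78 °C) to the lactol F11, which still fixes the olefin geometry. A samarium Barbier reaction (SmI2, HMPA, THF, −78 °C) on its ring-opened hydroxy enal form joins C19 to C20 and gives the allylic alcohol 35 directly, ahead of step 25.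

Further compounds
F1 | step 16 | ethylene ketal of 21 | IC1=C(C)[C@H](O[Si](C)(C)C(C)(C)C)CC12OCCO2
F2 | step 16 | C7 alkenyllithium from F1 | [Li]C1=C(C)[C@H](O[Si](C)(C)C(C)(C)C)CC12OCCO2
F3 | step 16 | C8 carbinol (both epimers) from F2 and 16 | OC(C1=C(C)[C@H](O[Si](C)(C)C(C)(C)C)CC13OCCO3)[C@@]1(C)CC[C@]2(C)CCC(C)(C)C[C@H]2[C@@H]1CO[Si](C(C)C)(C(C)C)C(C)C
F4 | step 16 | C8 ketone | O=C(C1=C(C)[C@H](O[Si](C)(C)C(C)(C)C)CC13OCCO3)[C@@]1(C)CC[C@]2(C)CCC(C)(C)C[C@H]2[C@@H]1CO[Si](C(C)C)(C(C)C)C(C)C
F5 | step 16 | single C8 carbinol, configured as in 24 | O[C@H](C1=C(C)[C@H](O[Si](C)(C)C(C)(C)C)CC13OCCO3)[C@@]1(C)CC[C@]2(C)CCC(C)(C)C[C@H]2[C@@H]1CO[Si](C(C)C)(C(C)C)C(C)C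
F6 | step 17 | (R)-4-(tert-butyldimethylsilyloxy)-2-iodocyclopent-2-en-1-one | O=C1C[C@@H](O[Si](C)(C)C(C)(C)C)C=C1I
F7 | step 17 | alkenylchromium dichloride from F6 | O=C1C[C@@H](O[Si](C)(C)C(C)(C)C)C=C1[Cr](Cl)Cl
F8 | step 17 | des-methyl coupling product | O=C1C[C@@H](O[Si](C)(C)C(C)(C)C)C=C1[C@@H](O)[C@@]1(C)CC[C@]2(C)CCC(C)(C)C[C@H]2[C@@H]1CO[Si](C(C)C)(C(C)C)C(C)C
F9 | step 17 | lithium enolate alkoxide after methyl addition | [Li]OC=1C[C@@H](O[Si](C)(C)C(C)(C)C)[C@H](C)C=1[C@@H](O[Li])[C@@]1(C)CC[C@]2(C)CCC(C)(C)C[C@H]2[C@@H]1CO[Si](C(C)C)(C(C)C)C(C)C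
F10 | step 17 | 5-O-tert-butyldimethylsilyl ether of 25 | O=C1C[C@@H](O[Si](C)(C)C(C)(C)C)[C@H](C)[C@@H]1[C@@H](O)[C@@]1(C)CC[C@]2(C)CCC(C)(C)C[C@H]2[C@@H]1CO[Si](C(C)C)(C(C)C)C(C)C
F11 | step 23 | C20 lactol of 31 (anomers) | CC1=C2C[C@@H](O[Si](c3ccccc3)(c3ccccc3)C(C)(C)C)[C@H](C)[C@@H]2[C@@H](OC1O)[C@@]1(C)CC[C@]2(C)CCC(C)(C)C[C@H]2[C@@H]1CI
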